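- I began with a small charge: the flask held 2.0 mM of solid substrate, which dissolves into starting material, and 2.0 µM of free catalyst. I followed one molecule to its fork: once dissolved, it either stayed starting material or went on to product.

| setting | grey | red | flask |
|---|---|---|---|
| solid substrate | 2 mM | 2 mM | 2.0 mM |
| free catalyst | 1 µM | 4 µM | 2.0 µM |
| remark | run made earlier | run made earlier |  |
| time |  |  | 2.5 min |

| run | time / s | product / % | starting material / % |
|---|---|---|---|
| grey | 10.0 | 0 | 2 |
| grey | 15.0 | 1 | 11 |
| grey | 25.0 | 0 | 10 |
| grey | 40.0 | 5 | 14 |
| grey | 80.0 | 6 | 28 |
| grey | 120 | 6 | 34 |
| red | 10.0 | 1 | 8 |
| red | 15.0 | 2 | 7 |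
| red | 25.0 | 4 | 7 |
| red | 40.0 | 5 | 15 |
| red | 80.0 | 13 | 23 |
| red | 120 | 12 | 30 |

(standard deviation of a reading: 2 percentage points)

* how much product there is at 2.5 min, in percent of the solid substrate charged
* concentration of starting material in solution at 2.5 min, in percent of saturation

- solid, in amounts per volume of the solution: solid substrate
- the numbers in the tables scatter with a standard deviation of 2 percentage points
- at the start none of the solid substrate is in solution
- starting material is what solid substrate becomes in solution
- starting material means what is dissolved; the solid is not counted in it

- Pooling the last two readings of each run, I found that the part of the dissolved material that had become product was 16.2% in the grey run and 32.1% in the red run.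
- My first doubt was that the catalyst might hold dissolved material uncounted, but even in the red run it came to 0.200% of the charge, against a scatter of 2 percentage points, so I dropped the doubt.
- My second doubt was how to interpolate: 4.00 times the catalyst gave 1.98 times the share, so a straight line seemed wrong. I took the geometric mean, 22.8%, as the capture share of the flask, the part of the dissolved material that has become product.
- My third doubt was that the grey share fell from 26.3% to 15.0% between 40.0 s and 120 s. The red share rose from 25.0% to 28.6%, however, so I kept mine, with an error of a few points.
- Extending the last rise of the dissolved total in a straight line gave 45.5% at 2.5 min, and so 10.4% product.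
- The forecast, higher than mine, said 12% product and 53% of saturation, from “an approach to saturation at roughly 70% of the charge”. Taking that ceiling, my starting material gave 50.2% of saturation.
- The flask gave 13.0% product and 60.5% of saturation.

    starting material + free catalyst → catalyst intermediate A (k = 12000 L mol⁻¹ s⁻¹)
    catalyst intermediate A ⇌ catalyst intermediate B (K = 0.980, k = 32.0 s⁻¹)
    catalyst intermediate B ⇌ free catalyst + product (K = 3.80 × 10⁻⁴ M, k = 340 s⁻¹)
    solid substrate ⇌ starting material, rate k4*(cs4 - [starting material]) while solid is left; crystals form when [starting material] > cs4 (solubility = 1.30 mM, k = 0.00820 s⁻¹)
    2 catalyst intermediate A → spent catalyst (k = 1.50 × 10⁵ L mol⁻¹ s⁻¹)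

- The capture share of the flask came to 24.9%, and my 22.8% on its 52.3% dissolved gives 11.9% product. On the same flask stopped at 40 s, it gives 4.27% against a simulated 4.74%. In the flask, starting material was made 3.47 times faster than it was used up at 0.979 min, and 5.17 times faster at 2.50 min. Used over made, the running capture share stood at 28.8% at the earlier time and 19.3% at the later.

(The runs stem from a simulated flask for substances that don't exist; noise was put on by code.)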